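## Retrosynthetic overview

1. The strategy rests on C4 of the cyclohexenone ring, a fully substituted ketal carbon between the C3 enol ether carbon and the C5 methylene that carries one methoxy and one aryloxy oxygen. Replacing the aryloxy group by methoxy makes C4 a non-stereogenic dimethyl ketal, so the C4–OAr bond is cut first, giving an aryl trimethylsilyl ether and (R)-6-allyl-3,4,4-trimethoxycyclohex-2-en-1-one.
2. The C6–allyl bond of the enone half is traced to an allyl dienol carbonate (enantioselective palladium-catalysed decarboxylative allylation), and this to 3,4,4-trimethoxycyclohex-2-en-1-one.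
3. Both six-membered rings go back to 3,4-dimethoxyphenol: O-allylation and Claisen rearrangement for the arene half, oxidative dearomatization in methanol and selective hydrogenation for the enone half.
4. Ring order: no ring is made from open-chain material. The cyclohexenone ring is obtained from the phenol by dearomatization and reduction, allylated at C6, and joined last to the intact arene ring through the ketal oxygen.

Key step: step 8

Remarks on the chemistry:
- Ring numbering used throughout: C1 is the carbonyl carbon, C2=C3 the enone double bond (C3 bears OMe), C4 the ketal carbon, C5 the CH2 and C6 the allyl-bearing carbon.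
- The target is (4R,6R), which places the aryloxy group and the C6 allyl group on opposite faces of the ring.
- The diamide bisphosphine ligand in step 7 is used as the antipode that delivers R at C6. The sense of induction is to be verified on the first run.

## Route

Step 1
Reactants: 1 3,4-dimethoxyphenol; 2 allyl bromide
Product: 3 allyl 3,4-dimethoxyphenyl ether
Conditions: K2CO3, acetone, reflux
Reagents that add atoms: none
Why: Williamson ether synthesis, in which the phenoxide formed by K2CO3 displaces bromide from the unhindered allylic halide in an SN2 reaction at oxygen.

Step 2
Reactants: 3 allyl 3,4-dimethoxyphenyl ether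
Product: 4 2-allyl-4,5-dimethoxyphenol
Conditions: PhNEt2, 195 °C, argon
Reagents that add atoms: none
Why: Aromatic Claisen rearrangement ([3,3]-sigmatropic shift, then tautomerization), which should deliver the allyl group to the free ortho carbon remote from the methoxy groups rather than to the ortho carbon flanked by the 3-methoxy group.

Step 3
Reactants: 4 2-allyl-4,5-dimethoxyphenol
Product: 5 (2-allyl-4,5-dimethoxyphenoxy)trimethylsilane
Conditions: (Me3Si)2NH, MeCN, reflux; evaporation and bulb-to-bulb distillation
Reagents that add atoms: hexamethyldisilazane, C[Si](C)(C)N[Si](C)(C)C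
Why: O-silylation of a phenol by hexamethyldisilazane releases only ammonia, so the moisture-sensitive aryl silyl ether should be obtained without aqueous work-up.

Step 4
Reactants: 1 3,4-dimethoxyphenol
Product: 6 3,4,4-trimethoxycyclohexa-2,5-dien-1-one
Conditions: PhI(OAc)2, MeOH, 0 °C; solid NaHCO3 on work-up
Reagents that add atoms: methanol, CO
Why: Oxidative dearomatization of a para-alkoxyphenol by the trivalent iodine reagent, in which the phenol oxygen binds iodine, iodobenzene departs and methanol adds at the methoxy-bearing para carbon to give the quinone monoketal.

Step 5
Reactants: 6 3,4,4-trimethoxycyclohexa-2,5-dien-1-one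
Product: 7 3,4,4-trimethoxycyclohex-2-en-1-one
Conditions: H2 (1 atm), RhCl(PPh3)3 (5 mol %), toluene, rt
Reagents that add atoms: none
Why: Chemoselective homogeneous hydrogenation with the monovalent rhodium complex should saturate only the unhindered 1,2-disubstituted C5=C6 bond, because the trisubstituted, methoxy-bearing C2=C3 bond of the vinylogous ester binds the metal much less readily and the neutral medium spares the ketal.

Step 6
Reactants: 7 3,4,4-trimethoxycyclohex-2-en-1-one; 8 allyl chloroformate
Product: 10 allyl 4,4,5-trimethoxycyclohexa-1,5-dien-1-yl carbonate, via lithium enolate 9 (not isolated)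
Conditions: LiN(SiMe3)2, TMEDA, THF, −78 °C; then 8, −78 °C to −40 °C; pH 7 buffer, Et3N-deactivated silica
Reagents that add atoms: none
Why: Kinetic enolization of the vinylogous ester can only take place at C6 because C4 is fully substituted, and the amine-solvated lithium enolate should be acylated at oxygen by the hard chloroformate (enol carbonate formation).

Step 7
Reactants: 10 allyl 4,4,5-trimethoxycyclohexa-1,5-dien-1-yl carbonate
Product: 11 (R)-6-allyl-3,4,4-trimethoxycyclohex-2-en-1-one
Conditions: Pd2(dba)3·CHCl3 (2.5 mol %), trans-11,12-bis[2-(diphenylphosphino)benzamido]-9,10-dihydro-9,10-ethanoanthracene (5.5 mol %; the antipode that gives 11), 1,4-dioxane, 23 °C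
Reagents that add atoms: none
Why: Decarboxylative asymmetric allylic alkylation of Tsuji–Trost type, in which zerovalent palladium ionizes the allyl carbonate, carbon dioxide is lost and the enolate recombines with the allyl unit at C6 inside the chiral pocket of the ligand, which selects the enolate face and sets C6 as R; the neutral, regiospecific enolate generation should suppress double allylation and loss of configuration at the new tertiary center, and C4 is not yet a stereocenter.

Step 8
Reactants: 11 (R)-6-allyl-3,4,4-trimethoxycyclohex-2-en-1-one; 5 (2-allyl-4,5-dimethoxyphenoxy)trimethylsilane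
Product: 13 (4R,6R)-6-allyl-4-(2-allyl-4,5-dimethoxyphenoxy)-3,4-dimethoxycyclohex-2-en-1-one, via oxocarbenium triflate 12 (not isolated)
Conditions: 5 (1.5 equiv), Me3SiOSO2CF3 (0.1 equiv), CH2Cl2, −78 °C; Et3N quench at −78 °C
Reagents that add atoms: none
Why: The silyl triflate silylates one ketal methoxy oxygen of 11, Me3SiOMe departs, and the O-methyl oxocarbenium ion 12 at C4 is captured by the oxygen of silyl ether 5, whose silyl group returns to triflate so that the acid turns over. This is the silyl triflate catalysed acetal exchange between a dimethyl ketal and a silyl ether, the reaction type by which aryl silyl ethers give O-aryl ketosides from cyclic oxocarbenium ions. No ring is closed; only the C4–OAr bond is formed in place of one of the two C4–OMe bonds. The new C4 stereocenter is controlled by C6: with the allyl group pseudoequatorial on the half-chair, axial attack on 12 places the aryloxy group pseudoaxial and therefore trans to the allyl group, and since aryloxide is the better leaving group the mixed ketal can re-ionize, so the C4 epimers should drain into this same isomer, which is also favoured by donation from the geminal methoxy oxygen into the pseudoaxial C–OAr bond. The step needs selection between the two diastereotopic methoxy positions, attack through oxygen rather than through the electron-rich arene carbon, and survival of 12 against proton loss from C5 (which would aromatize the ring to phenol 4) and of C6 against enolization. The biased half-chair, the hard silyloxy oxygen meeting a hindered fully substituted cation, and the cold, base-free, catalytic-acid conditions with a cold amine quench are relied on for these.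

## Compound list

1 | 3,4-dimethoxyphenol | COc1ccc(O)cc1OC | starting material
2 | allyl bromide | C=CCBr | starting material
3 | allyl 3,4-dimethoxyphenyl ether | C=CCOc1ccc(OC)c(OC)c1 | intermediate
4 | 2-allyl-4,5-dimethoxyphenol | C=CCc1cc(OC)c(OC)cc1O | intermediate
5 | (2-allyl-4,5-dimethoxyphenoxy)trimethylsilane | C=CCc1cc(OC)c(OC)cc1O[Si](C)(C)C | intermediate
6 | 3,4,4-trimethoxycyclohexa-2,5-dien-1-one | COC1=CC(=O)C=CC1(OC)OC | intermediate
7 | 3,4,4-trimethoxycyclohex-2-en-1-one | COC1=CC(=O)CCC1(OC)OC | intermediate
8 | allyl chloroformate | C=CCOC(=O)Cl | starting material
9 | lithium 4,4,5-trimethoxycyclohexa-1,5-dien-1-olate (C1–C6 enolate of 7) | [Li+].[O-]C1=CCC(OC)(OC)C(OC)=C1 | intermediate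
10 | allyl 4,4,5-trimethoxycyclohexa-1,5-dien-1-yl carbonate | C=CCOC(=O)OC1=CCC(OC)(OC)C(OC)=C1 | intermediate
11 | (R)-6-allyl-3,4,4-trimethoxycyclohex-2-en-1-one | COC1(OC)C[C@@H](CC=C)C(=O)C=C1OC | intermediate
12 | (R)-5-allyl-2-methoxy-4-oxocyclohex-2-en-1-ylidene(methyl)oxonium triflate (O-methyl oxocarbenium ion at C4) | C=CC[C@@H]1CC(=[O+]C)C(OC)=CC1=O.[O-]S(=O)(=O)C(F)(F)F | intermediate
13 | (4R,6R)-6-allyl-4-(2-allyl-4,5-dimethoxyphenoxy)-3,4-dimethoxycyclohex-2-en-1-one (CNP0352100.3) | C=CCc1cc(OC)c(OC)cc1O[C@]1(OC)C[C@@H](CC=C)C(=O)C=C1OC | target

## Step count and risks

Total step count: 8.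
Longest linear sequence: 5 steps (1 → 6 → 7 → 10 → 11 → 13, steps 4 to 8); the arene branch (steps 1 to 3) joins in step 8.

Steps most likely to fail:

1. Step 8. Ionization at C4 may be followed by proton loss from C5 and aromatization of the enone ring. The facial selectivity at C4 may be incomplete, the arene may attack through carbon, or the acid may enolize C6 and erode its configuration. Fallback: the methoxy-to-aryloxy exchange is moved forward to a stage where the ketal carbon is flanked only by sp2 carbons, so that its oxocarbenium ion has no ring proton to lose. It sets out from dienone 6 and silyl ether 5, which under Me3SiOSO2CF3 (catalytic) in CH2Cl2 at −78 °C should give racemic 4-(2-allyl-4,5-dimethoxyphenoxy)-3,4-dimethoxycyclohexa-2,5-dien-1-one F1. Conjugate reduction of its unsubstituted enone double bond with catalytic [(Ph3P)CuH]6 and PhSiH3 (hydrogenation is excluded by the allyl group) should give racemic 4-(2-allyl-4,5-dimethoxyphenoxy)-3,4-dimethoxycyclohex-2-en-1-one F2. Enolization with LiN(SiMe3)2 and TMEDA and trapping with allyl chloroformate 8 should give racemic allyl 4-(2-allyl-4,5-dimethoxyphenoxy)-4,5-dimethoxycyclohexa-1,5-dien-1-yl carbonate F3. The palladium catalyst and ligand of step 7, in the enantiomeric series that leads to 13, should then set C6 as R irrespective of C4, giving 13 together with its C4 epimer, (4S,6R)-6-allyl-4-(2-allyl-4,5-dimethoxyphenoxy)-3,4-dimethoxycyclohex-2-en-1-one F4, from which 13 is separated by chromatography. The fallback comes back to the route at 13, at the cost of the material that ends as the C4 epimer.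

2. Step 7. The enolizable tertiary center at C6 may lose enantiopurity through proton exchange of the palladium enolate or through weak facial discrimination; a second allylation may compete; and the dienol carbonate may lose methanol and aromatize before it reacts. Fallback: stereocontrol by catalysis is replaced by a racemic alkylation and a physical resolution. It sets out from enone 7, which with LiN(iPr)2 in THF at −78 °C and then allyl bromide 2 should give racemic 6-allyl-3,4,4-trimethoxycyclohex-2-en-1-one F5 by kinetic alkylation at C6. Preparative chromatography on a chiral stationary phase (amylose tris(3,5-dimethylphenylcarbamate)) should then deliver 11 and set aside (S)-6-allyl-3,4,4-trimethoxycyclohex-2-en-1-one F6. The fallback comes back to the route at 11.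

3. Step 6. Acylation at carbon may compete with acylation at oxygen, proton transfer between enolate and product may scramble the material, and traces of acid during isolation may trigger loss of methanol from the dienol carbonate and aromatization. Fallback: the enol carbonate is not made at all. It sets out from enone 7, whose lithium enolate 9 (LiN(SiMe3)2, LiCl, THF, −78 °C) is allylated directly with allyl acetate in the presence of Pd2(dba)3·CHCl3 and the BINAP antipode that gives the R ketone, an intermolecular enantioselective allylic alkylation of a preformed lithium enolate under zerovalent palladium catalysis. This should give 11 in one operation; no compound beyond those of the list is made (F0), and the fallback comes back to the route at 11.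

## Further compounds

F1 | step 8 | racemic 4-(2-allyl-4,5-dimethoxyphenoxy)-3,4-dimethoxycyclohexa-2,5-dien-1-one | C=CCc1cc(OC)c(OC)cc1OC1(OC)C=CC(=O)C=C1OC
F2 | step 8 | racemic 4-(2-allyl-4,5-dimethoxyphenoxy)-3,4-dimethoxycyclohex-2-en-1-one | C=CCc1cc(OC)c(OC)cc1OC1(OC)CCC(=O)C=C1OC
F3 | step 8 | racemic allyl 4-(2-allyl-4,5-dimethoxyphenoxy)-4,5-dimethoxycyclohexa-1,5-dien-1-yl carbonate | C=CCOC(=O)OC1=CCC(OC)(Oc2cc(OC)c(OC)cc2CC=C)C(OC)=C1
F4 | step 8 | (4S,6R)-6-allyl-4-(2-allyl-4,5-dimethoxyphenoxy)-3,4-dimethoxycyclohex-2-en-1-one | C=CCc1cc(OC)c(OC)cc1O[C@@]1(OC)C[C@@H](CC=C)C(=O)C=C1OC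
F5 | step 7 | racemic 6-allyl-3,4,4-trimethoxycyclohex-2-en-1-one | COC1(OC)CC(CC=C)C(=O)C=C1OC
F6 | step 7 | (S)-6-allyl-3,4,4-trimethoxycyclohex-2-en-1-one | COC1(OC)C[C@H](CC=C)C(=O)C=C1OC
F0 | step 6 | none | none
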